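**Plan**

- Retrosynthesis: the angelate is removed first (C3–O). The C6=C7–C8=O enone is traced back to a silyl-protected C8 carbinol and the C4 hydroxyl to an enolate oxidation. Ring A is then cut at C1–C10 and C2–C3 into a cyclohexenyl propanal and a two-carbon unit, and the C4–C5 bond is cut last by a [3,3] shift back to a carvone-derived cyclohexenol.
- Forward: ring B is the carvone ring (carvone C1–C6 become C9, C10, C5, C6, C7, C8; its methyl is C14, its isopropenyl C11–C13). A Johnson–Claisen rearrangement attaches C3–C4–C15 at C5, ring A is closed onto ring B in one operation, and the C4 hydroxyl, the ester and the enone follow.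
- Enabling feature: in ring A the methyl-bearing quaternary C10 and the oxygen-bearing C3 are linked by the unsubstituted C1–C2 bridge. A tertiary C10 radical (from the C9=C10 alkene of ring B) and a C3 aldehyde can therefore be spanned by phenyl vinyl sulfone as an ethylene equivalent. The sulfone on C2 then blocks C2 for the C4 hydroxylation and is removed.
- Stereochemistry: (S)-carvone is the only source of chirality. Its centre (C7) relays to C8 (enolate hydroxylation), C9 (Luche reduction), C5 (suprafacial Claisen) and C10 (anti radical addition). C4 and C3 are set on the rigid trans-decalin, and C7, C8 and C9 lose their stereochemistry by the end.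

Key step: step 7

Remark: the target is read as 3β-angeloyloxy-4α,11-dihydroxyeudesm-6-en-8-one (3S,4S,5R,10R; ester = (Z)-2-methylbut-2-enoate); eudesmane numbering (C14 on C10, C15 on C4, C11–C13 on C7; C10 methyl = β) is used for the decalins and for the ring carbons of their precursors.

**Step 1**
Reactants: 1 (S)-(+)-carvone
Product: 2 trans-6-hydroxycarvone
Conditions: LiN(i-Pr)2, THF, −78 °C; then 2-(phenylsulfonyl)-3-phenyloxaziridine, −78 °C; aq NH4Cl
Reagents that add atoms: 2-(phenylsulfonyl)-3-phenyloxaziridine, O=S(=O)(c1ccccc1)N1OC1c1ccccc1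
Why: Kinetic deprotonation of the enone at the α′ carbon (C8) gives the cross-conjugated lithium enolate, and its oxidation by the N-sulfonyloxaziridine (enolate hydroxylation) should occur anti to the neighbouring isopropenyl group, placing the C8 hydroxyl trans to C7.

**Step 2**
Reactants: 2 trans-6-hydroxycarvone
Product: 3 silyl ether
Conditions: t-BuMe2SiCl, imidazole, DMF, 23 °C
Reagents that add atoms: tert-butyldimethylsilyl chloride, C[Si](C)(Cl)C(C)(C)C
Why: Standard silylation of the secondary alcohol keeps C8 at the alcohol level, out of conjugation with the later C9=C10 alkene, until the last step.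

**Step 3**
Reactants: 3 silyl ether
Product: 4 allylic alcohol
Conditions: NaBH4, CeCl3·7H2O, MeOH, −78 → 0 °C
Reagents that add atoms: none
Why: Luche 1,2-reduction with axial hydride delivery on the face opposite to the isopropenyl group (as carvone itself behaves) should give the C9 carbinol cis to the isopropenyl group and trans to the silyl ether.

**Step 4**
Reactants: 4 allylic alcohol; 5 triethyl orthopropionate
Product: 7 ethyl ester, via mixed ketene acetal 6 (not isolated)
Conditions: 5 (6 equiv), EtCO2H (10 mol %), 140 °C, EtOH distilled off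
Reagents that add atoms: none
Why: Johnson–Claisen rearrangement, whose suprafacial [3,3] shift forms the C4–C5 bond on the face that carried the C9 oxygen (sets C5) and moves the alkene to C9=C10, while C4 forms as an epimer mixture that is corrected in step 9.

**Step 5**
Reactants: 7 ethyl ester
Product: 9 hydroxy ester, via alkylmercury acetate 8 (not isolated)
Conditions: Hg(OAc)2 (1.1 equiv), THF/H2O (1:1), 23 °C; then 3 M NaOH, NaBH4, 0 °C
Reagents that add atoms: water, O; Hg(OAc)2, CC(=O)O[Hg]OC(C)=O (its atoms stay only in 8)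
Why: Oxymercuration–demercuration (Markovnikov hydration) should take the unhindered 1,1-disubstituted isopropenyl alkene in preference to the trisubstituted ring alkene flanked by the silyl ether, giving the C11 tertiary alcohol.

**Step 6**
Reactants: 9 hydroxy ester
Product: 10 aldehyde
Conditions: i-Bu2AlH (2.2 equiv), CH2Cl2, −78 °C; Rochelle salt work-up
Reagents that add atoms: none
Why: Partial reduction of the ester through the aluminium hemiacetal that is stable at −78 °C (one equivalent is consumed by the tertiary alcohol) gives the C3 aldehyde.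

**Step 7**
Reactants: 10 aldehyde; 11 phenyl vinyl sulfone
Product: 14 trans-decalin β-hydroxy sulfone, via tertiary C10 radical 12 (not isolated), via α-sulfonyl carbanion 13 (not isolated)
Conditions: Fe(acac)3 (30 mol %), PhSiH3 (2.5 equiv), 11 (3 equiv), EtOH/(CH2OH)2 (5:1), N2, 23 → 40 °C
Reagents that add atoms: none
Why: Proposed new method: an iron hydride formed from Fe(acac)3 and PhSiH3 transfers a hydrogen atom to C9 of the trisubstituted alkene, the tertiary C10 radical adds to phenyl vinyl sulfone (Giese addition, C1–C10 bond), divalent iron reduces the α-sulfonyl radical to a carbanion (radical–polar crossover), and this adds to the C3 aldehyde (C2–C3 bond) before the alkoxide is protonated by the solvent. The closest known reaction type is the iron-hydride-initiated radical–polar crossover annulation of γ,δ-unsaturated aldehydes with enones or enals, which ends in an aldol addition, together with the known hydrogen-atom-transfer Giese coupling of alkenes with vinyl sulfones; new is the capture of the sulfonyl-stabilised carbanion by the aldehyde. Ring A closes in the polar step as a 6-exo-trig addition of C2 to the carbonyl carbon C3. C10 is set in the intermolecular radical step by approach of the acceptor anti to the equatorial C5 side chain on the all-equatorial chair of ring B, which puts C1 trans to C4 and the methyl group axial (trans ring fusion); the centres formed at C2 and C3 need no control because steps 8 to 11 erase or reset them. The step needs hydrogen-atom transfer at one alkene only and capture of the radical by the sulfone, not by the aldehyde; the substrate secures this with a single electron-rich alkene (the isopropenyl group was hydrated in step 5) and a nucleophilic tertiary radical.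

**Step 8**
Reactants: 14 trans-decalin β-hydroxy sulfone
Product: 15 β-keto sulfone
Conditions: Dess–Martin periodinane, CH2Cl2, 23 °C
Reagents that add atoms: none
Why: Dess–Martin oxidation of the only secondary alcohol (tertiary alcohol and silyl ether are inert) merges the C3 epimers into the β-keto sulfone.

**Step 9**
Reactants: 15 β-keto sulfone
Product: 16 4α-hydroxy β-keto sulfone
Conditions: LiN(i-Pr)2 (3.5 equiv), THF, −78 → 0 °C; then 2-(phenylsulfonyl)-3-phenyloxaziridine (1.1 equiv), −78 °C; aq NH4Cl
Reagents that add atoms: 2-(phenylsulfonyl)-3-phenyloxaziridine, O=S(=O)(c1ccccc1)N1OC1c1ccccc1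
Why: Proposed new method: once the alkoxide and the sulfonyl-stabilised C2 anion have formed, further base can only remove the C4 methine proton, and the resulting α′-enolate carbon (the more reactive site of the dianion, as in the known γ-alkylation of β-keto sulfone and β-keto ester dianions) should be hydroxylated by the oxaziridine (closest known type: oxaziridine oxidation of ketone enolates) from the α-face, anti to the axial C10 methyl group, which sets C4 with the hydroxyl equatorial and the methyl axial.

**Step 10**
Reactants: 16 4α-hydroxy β-keto sulfone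
Product: 17 4α-hydroxy-3-ketone
Conditions: Al(Hg), THF/H2O (9:1), 0 → 23 °C
Reagents that add atoms: none
Why: Reductive desulfonylation of a β-keto sulfone with aluminium amalgam (electron transfer, loss of sulfinate, protonation of the enolate) removes the activating group from C2 and should leave the tertiary α-ketol intact.

**Step 11**
Reactants: 17 4α-hydroxy-3-ketone
Product: 18 3β,4α-diol
Conditions: NaBH4, MeOH, 0 °C
Reagents that add atoms: none
Why: Hydride reduction of the cyclohexanone by axial attack from the α-face, away from the axial C4 methyl group, should give the equatorial 3β-alcohol trans to the C4 hydroxyl.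

**Step 12**
Reactants: 18 3β,4α-diol; 19 angelic acid
Product: 21 angelate, via mixed anhydride 20 (not isolated)
Conditions: 19, 2,4,6-trichlorobenzoyl chloride, Et3N, toluene, 23 °C; then 18, 80 °C
Reagents that add atoms: 2,4,6-trichlorobenzoyl chloride, O=C(Cl)c1c(Cl)cc(Cl)cc1Cl (its atoms stay only in 20)
Why: Yamaguchi-type esterification through the mixed anhydride, run without a nucleophilic catalyst so that the (Z)-alkene does not isomerise, acylates the only secondary alcohol while the two tertiary alcohols stay free.

**Step 13**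
Reactants: 21 angelate
Product: 22 triol
Conditions: HF·pyridine, THF/pyridine, 0 → 23 °C
Reagents that add atoms: none
Why: Fluoride cleavage of the silyl ether under buffered conditions leaves the angelate and the tertiary alcohols untouched.

**Step 14**
Reactants: 22 triol
Product: 24 target, via 8-ketone 23 (not isolated)
Conditions: IBX (4 equiv), DMSO, 23 → 75 °C
Reagents that add atoms: none
Why: IBX oxidises the only secondary alcohol to the C8 ketone and then dehydrogenates it by enol oxidation, and because C10 is quaternary the new double bond can only form between C6 and C7, giving the 7-substituted enone.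

**Compound list**

1 | (S)-(+)-carvone, (5S)-2-methyl-5-(prop-1-en-2-yl)cyclohex-2-en-1-one | CC1=CC[C@@H](CC1=O)C(C)=C | starting material
2 | (5R,6R)-6-hydroxy-2-methyl-5-(prop-1-en-2-yl)cyclohex-2-en-1-one (hydroxyl trans to isopropenyl) | CC1=CC[C@H](C(C)=C)[C@@H](O)C1=O | intermediate
3 | (5R,6R)-6-[(tert-butyldimethylsilyl)oxy]-2-methyl-5-(prop-1-en-2-yl)cyclohex-2-en-1-one | CC1=CC[C@H](C(C)=C)[C@@H](O[Si](C)(C)C(C)(C)C)C1=O | intermediate
4 | (1R,5R,6R)-6-[(tert-butyldimethylsilyl)oxy]-2-methyl-5-(prop-1-en-2-yl)cyclohex-2-en-1-ol (1-OH trans to 6-OSi, cis to isopropenyl) | CC1=CC[C@H](C(C)=C)[C@@H](O[Si](C)(C)C(C)(C)C)[C@@H]1O | intermediate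
5 | triethyl orthopropionate (1,1,1-triethoxypropane) | CCC(OCC)(OCC)OCC | starting material
6 | mixed ketene acetal of 4 (1-ethoxyprop-1-enyl ether at the C9 oxygen) | CC1=CC[C@H](C(C)=C)[C@@H](O[Si](C)(C)C(C)(C)C)[C@@H]1OC(OCC)=CC | intermediate
7 | ethyl 2-[(1S,4S,5R)-4-[(tert-butyldimethylsilyl)oxy]-2-methyl-5-(prop-1-en-2-yl)cyclohex-2-en-1-yl]propanoate (both epimers at the propanoate α-carbon, C4) | CCOC(=O)C(C)[C@@H]1C[C@H](C(C)=C)[C@@H](O[Si](C)(C)C(C)(C)C)C=C1C | intermediate
8 | alkylmercury acetate from 7 (C11 hydroxyl, acetoxymercurio group on C12) | CCOC(=O)C(C)[C@@H]1C[C@H](C(C)(O)C[Hg]OC(C)=O)[C@@H](O[Si](C)(C)C(C)(C)C)C=C1C | intermediate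
9 | ethyl 2-[(1S,4S,5S)-4-[(tert-butyldimethylsilyl)oxy]-5-(2-hydroxypropan-2-yl)-2-methylcyclohex-2-en-1-yl]propanoate | CCOC(=O)C(C)[C@@H]1C[C@H](C(C)(C)O)[C@@H](O[Si](C)(C)C(C)(C)C)C=C1C | intermediate
10 | 2-[(1S,4S,5S)-4-[(tert-butyldimethylsilyl)oxy]-5-(2-hydroxypropan-2-yl)-2-methylcyclohex-2-en-1-yl]propanal | O=CC(C)[C@@H]1C[C@H](C(C)(C)O)[C@@H](O[Si](C)(C)C(C)(C)C)C=C1C | intermediate
11 | phenyl vinyl sulfone (ethenylsulfonylbenzene) | C=CS(=O)(=O)c1ccccc1 | starting material
12 | tertiary C10 radical formed from 10 by hydrogen-atom transfer to C9 | O=CC(C)[C@@H]1C[C@H](C(C)(C)O)[C@@H](O[Si](C)(C)C(C)(C)C)C[C]1C | intermediate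
13 | α-sulfonyl carbanion after addition of 12 to 11 and one-electron reduction (C10 quaternary, C1 trans to C4) | O=CC(C)[C@@H]1C[C@H](C(C)(C)O)[C@@H](O[Si](C)(C)C(C)(C)C)C[C@@]1(C)C[CH-]S(=O)(=O)c1ccccc1 | intermediate
14 | 8α-[(tert-butyldimethylsilyl)oxy]-2-(phenylsulfonyl)eudesmane-3,11-diol; trans-decalin (5α-H, 10β-methyl), 7β side chain; epimers at C2, C3, C4 | CC1C(O)C(S(=O)(=O)c2ccccc2)C[C@]3(C)C[C@H](O[Si](C)(C)C(C)(C)C)[C@@H](C(C)(C)O)C[C@@H]13 | intermediate
15 | 8α-[(tert-butyldimethylsilyl)oxy]-11-hydroxy-2-(phenylsulfonyl)eudesman-3-one (5α-H, 10β-methyl; epimers at C2, C4) | CC1C(=O)C(S(=O)(=O)c2ccccc2)C[C@]3(C)C[C@H](O[Si](C)(C)C(C)(C)C)[C@@H](C(C)(C)O)C[C@@H]13 | intermediate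
16 | 8α-[(tert-butyldimethylsilyl)oxy]-4α,11-dihydroxy-2-(phenylsulfonyl)eudesman-3-one (4β-methyl; epimers at C2) | C[C@@]1(O)C(=O)C(S(=O)(=O)c2ccccc2)C[C@]3(C)C[C@H](O[Si](C)(C)C(C)(C)C)[C@@H](C(C)(C)O)C[C@@H]13 | intermediate
17 | 8α-[(tert-butyldimethylsilyl)oxy]-4α,11-dihydroxyeudesman-3-one | C[C@@]1(O)C(=O)CC[C@]3(C)C[C@H](O[Si](C)(C)C(C)(C)C)[C@@H](C(C)(C)O)C[C@@H]13 | intermediate
18 | 8α-[(tert-butyldimethylsilyl)oxy]eudesmane-3β,4α,11-triol | C[C@@]1(O)[C@@H](O)CC[C@]3(C)C[C@H](O[Si](C)(C)C(C)(C)C)[C@@H](C(C)(C)O)C[C@@H]13 | intermediate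
19 | angelic acid, (Z)-2-methylbut-2-enoic acid | C/C=C(/C)C(=O)O | starting material
20 | angelic 2,4,6-trichlorobenzoic mixed anhydride | C/C=C(/C)C(=O)OC(=O)c1c(Cl)cc(Cl)cc1Cl | intermediate
21 | 3β-angeloyloxy-8α-[(tert-butyldimethylsilyl)oxy]eudesmane-4α,11-diol | C/C=C(/C)C(=O)O[C@H]1CC[C@]2(C)C[C@H](O[Si](C)(C)C(C)(C)C)[C@@H](C(C)(C)O)C[C@H]2[C@]1(C)O | intermediate
22 | 3β-angeloyloxyeudesmane-4α,8α,11-triol | C/C=C(/C)C(=O)O[C@H]1CC[C@]2(C)C[C@H](O)[C@@H](C(C)(C)O)C[C@H]2[C@]1(C)O | intermediate
23 | 3β-angeloyloxy-4α,11-dihydroxyeudesman-8-one | C/C=C(/C)C(=O)O[C@H]1CC[C@]2(C)CC(=O)[C@@H](C(C)(C)O)C[C@H]2[C@]1(C)O | intermediate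
24 | 3β-angeloyloxy-4α,11-dihydroxyeudesm-6-en-8-one (3S,4S,5R,10R) | C/C=C(/C)C(=O)O[C@H]1CC[C@]2(C)CC(=O)C(C(C)(C)O)=C[C@H]2[C@]1(C)O | target

**Step count and risks**

Total steps: 14. Longest linear sequence: 14 (from 1; compounds 5, 11 and 19 enter as purchased).

Steps most likely to fail:

1. Step 7 (proposed new method). The α-sulfonyl intermediate may be protonated or quenched by hydrogen-atom transfer before it closes onto the aldehyde; the acceptor may also approach syn to the C5 side chain and give the cis ring fusion. Fallback with known chemistry, setting out from hydroxy ester 9: the same iron-hydride Giese coupling with 11, which needs no polar closure, should give the open-chain sulfone ester F1. LiN(SiMe3)2 in THF then closes ring A by intramolecular acylation of the sulfonyl carbanion by the ester (Dieckmann-type condensation, driven by deprotonation of the acidic product). This returns to the route at β-keto sulfone 15, and steps 6 and 8 are no longer needed.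

2. Step 9 (proposed new method). Deprotonation at the hindered tertiary C4–H (the axial proton lies under the C10 methyl group) may be incomplete, so that the monoanion is oxidised at C2 or starting material returns. Fallback with known, regiodefined chemistry, setting out from 15: Al(Hg) desulfonylation gives the 4-methyl-3-ketone F2. Its kinetic lithium enolate (less hindered C2) is selenenylated with PhSeBr to selenide F3, and H2O2 oxidation with selenoxide syn-elimination gives the C1=C2 enone F4. In F4 the only enolisable position is C4 (C10 is quaternary), so LiN(i-Pr)2 followed by the same oxaziridine should give the 4α-hydroxy enone F5 by α-face attack. Hydrogenation (H2, Pd/C) saturates C1=C2 and returns to the route at 17.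

3. Step 14. The β-hydroxy ketone may dehydrate or undergo retro-aldol cleavage at 75 °C before dehydrogenation, or dehydrogenation at the tertiary α-carbon may be slow. Fallback, setting out from 22: Dess–Martin oxidation at 23 °C gives ketone 23, which is isolated. PhSeCl in EtOAc selenenylates its more substituted enol to the C7 selenide F6, and H2O2/pyridine at 0 °C triggers selenoxide syn-elimination, which can only run towards C6. This returns to the route at 24.

**Further compounds**

F1 | step 7 | ethyl 2-[(1S,2S,4S,5S)-4-[(tert-butyldimethylsilyl)oxy]-5-(2-hydroxypropan-2-yl)-2-methyl-2-[2-(phenylsulfonyl)ethyl]cyclohexyl]propanoate (open-chain Giese adduct, C1 trans to C4) | CCOC(=O)C(C)[C@@H]1C[C@H](C(C)(C)O)[C@@H](O[Si](C)(C)C(C)(C)C)C[C@@]1(C)CCS(=O)(=O)c1ccccc1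
F2 | step 9 | 8α-[(tert-butyldimethylsilyl)oxy]-11-hydroxyeudesman-3-one (epimers at C4) | CC1C(=O)CC[C@]3(C)C[C@H](O[Si](C)(C)C(C)(C)C)[C@@H](C(C)(C)O)C[C@@H]13
F3 | step 9 | 8α-[(tert-butyldimethylsilyl)oxy]-11-hydroxy-2-(phenylselanyl)eudesman-3-one | CC1C(=O)C([Se]c2ccccc2)C[C@]3(C)C[C@H](O[Si](C)(C)C(C)(C)C)[C@@H](C(C)(C)O)C[C@@H]13
F4 | step 9 | 8α-[(tert-butyldimethylsilyl)oxy]-11-hydroxyeudesm-1-en-3-one | CC1C(=O)C=C[C@]3(C)C[C@H](O[Si](C)(C)C(C)(C)C)[C@@H](C(C)(C)O)C[C@@H]13
F5 | step 9 | 8α-[(tert-butyldimethylsilyl)oxy]-4α,11-dihydroxyeudesm-1-en-3-one | C[C@@]1(O)C(=O)C=C[C@]3(C)C[C@H](O[Si](C)(C)C(C)(C)C)[C@@H](C(C)(C)O)C[C@@H]13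
F6 | step 14 | 3β-angeloyloxy-4α,11-dihydroxy-7-(phenylselanyl)eudesman-8-one | C/C=C(/C)C(=O)O[C@H]1CC[C@]2(C)CC(=O)C([Se]c3ccccc3)(C(C)(C)O)C[C@H]2[C@]1(C)O
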